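Ring C (C9a, C1, C12, C11, C10, C9) is cut at both bonds that tie it to the pyrrole, C1–C12 and C9a–C9. The plan exploits the enamine-like C9a=C1 edge of the pyrrole as a 1,2-bis-nucleophile. It also exploits the 1,4-relation of C9 and C12 in ring C, written as a bis-electrophile: an aldehyde (C9) and the β-carbon of an α-methylbutenolide (C12). One acid-catalysed operation joins a 2-acyl-N-allylpyrrole with this aldehyde–butenolide, forms both bonds, closes ring C and sets C12 and C13 from C11 alone. Convex-face hydroallylation (C9, C10), ring-closing metathesis (azepine) and a reagent-controlled ketone reduction (side lactone) finish the synthesis.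

Key step: step 8

Numbering used below:
- Pyrrole: N4, C3 (bears the side lactone), C2, C1, C9a.
- Azepine: N4, C5–C9, C9a.
- Ring C: C9, C10 (ethyl C16–C17), C11 (O), C12, C1, C9a.
- Fused lactone: C11–O–C14(=O)–C13(CH3)–C12.
- Side lactone: C18–C21.

The ligand enantiomer in the ProPhenol/Et2Zn catalyst is chosen to give the 5S butenolide in step 3.

Step 1
Reactants: 1 propanal; 2 nitromethane
Product: 3 1-nitrobutan-2-ol (racemic)
Conditions: Et3N (10 mol %), THF, 0 °C to rt
Reagents that add atoms: none
Why: The Henry (nitroaldol) addition to an unhindered aldehyde is reliable, and the carbinol centre is erased in step 2.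

Step 2
Reactants: 3 1-nitrobutan-2-ol
Product: 5 (E)-1-nitrobut-1-ene, via 1-nitrobutan-2-yl mesylate 4 (not isolated)
Conditions: MsCl, Et3N (2.2 equiv), CH2Cl2, −10 °C
Reagents that add atoms: none
Why: Mesylation followed by E1cB elimination of a β-nitro alcohol should give the conjugated (E)-nitroalkene as the more stable isomer.

Step 3
Reactants: 5 (E)-1-nitrobut-1-ene; 6 3-methylfuran-2(5H)-one
Product: 7 (5S)-3-methyl-5-(1-nitrobutan-2-yl)furan-2(5H)-one (epimers at C10)
Conditions: Et2Zn (20 mol %), ProPhenol (10 mol %; enantiomer chosen for the 5S product), 4 Å MS, THF, rt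
Reagents that add atoms: none
Why: In this direct catalytic asymmetric vinylogous Michael addition, the zinc dienolate attacks the nitroalkene through its γ-carbon inside the chiral dinuclear pocket, which sets C11; the configuration at C10 is irrelevant because step 8 erases it.

Step 4
Reactants: 7 (5S)-3-methyl-5-(1-nitrobutan-2-yl)furan-2(5H)-one
Product: 8 2-[(2S)-4-methyl-5-oxo-2,5-dihydrofuran-2-yl]butanal (epimers at C10)
Conditions: aq TiCl3 (4.5 equiv), NH4OAc buffer (pH 5–6), THF/H2O, 0 °C to rt
Reagents that add atoms: water, O
Why: The reductive Nef reaction turns the primary nitro group into the aldehyde through the imine at nearly neutral pH, which should spare the butenolide and the C11 centre.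

Step 5
Reactants: 9 pyrrole; 10 allyl bromide
Product: 11 1-allylpyrrole
Conditions: KOH, DMSO, rt
Reagents that add atoms: none
Why: N-alkylation (SN2) of the potassium pyrrolide in a dipolar aprotic solvent favours nitrogen over carbon.

Step 6
Reactants: 12 (S)-4-methoxy-3-methyl-4-oxobutanoic acid
Product: 13 methyl (S)-4-chloro-2-methyl-4-oxobutanoate
Conditions: (COCl)2, DMF (cat.), CH2Cl2, 0 °C to rt
Reagents that add atoms: oxalyl chloride, O=C(Cl)C(=O)Cl
Why: Acid chloride formation through the Vilsmeier-type chloroiminium salt does not touch the C20 centre, which is β to the reacting carbonyl.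

Step 7
Reactants: 11 1-allylpyrrole; 13 methyl (S)-4-chloro-2-methyl-4-oxobutanoate
Product: 14 methyl (2S)-4-(1-allylpyrrol-2-yl)-2-methyl-4-oxobutanoate
Conditions: DBN (1,5-diazabicyclo[4.3.0]non-5-ene, 15 mol %), toluene, 110 °C
Reagents that add atoms: none
Why: Nucleophile-catalysed Friedel–Crafts acylation of an N-alkylpyrrole goes to the α-carbon and needs no strong Lewis acid that could attack the allyl group.

Step 8
Reactants: 8 2-[(2S)-4-methyl-5-oxo-2,5-dihydrofuran-2-yl]butanal; 14 methyl (2S)-4-(1-allylpyrrol-2-yl)-2-methyl-4-oxobutanoate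
Product: 17 tricyclic alkenylpyrrole lactone (11S 12S 13S 20S), via pyrrolyl carbinol 15 (not isolated), via alkenylpyrrole 16 (not isolated)
Conditions: Tf2NH (20 mol %), CH2Cl2/(CF3)2CHOH 4:1, 4 Å MS, 0.01 M, 14 added over 4 h to 8 (1.3 equiv), 0 to 40 °C
Reagents that add atoms: none
Why: The acid activates the aldehyde of 8, the free α'-carbon C9a of 14 attacks it in a Friedel–Crafts hydroxyalkylation (bond C9a–C9), carbinol 15 loses water through its azafulvenium ion to give alkenylpyrrole 16, and the neighbouring β-carbon C1, which is meta to the acyl group, then adds to the acid-activated butenolide at C12 (bond C1–C12) with rearomatisation and ketonisation. The closest known reaction types are the acid-catalysed condensation of α-free pyrrole-2-carbonyl compounds with aldehydes and the intramolecular Friedel–Crafts-type Michael addition of pyrroles to unsaturated carbonyl compounds. The first bond is intermolecular and closes no ring, and the second closes ring C in a 6-exo-trig mode on the C12=C13 bond. C12 is set by C11, because the short link C9a–C9=C10 can bring C1 only to the butenolide face that carries C10 (cis fusion, H-11 and H-12 cis), and C13 is set by protonation of the lactone enol from the convex face, which places H-13 cis to H-12 and the methyl group on the concave face. The step needs α' attack before β attack on the aldehyde, aldehyde before butenolide, and ring closure before capture of the cation by a second pyrrole; to secure this, the 2-acyl group blocks C3, leaves C9a and C1 as the only nucleophilic carbons and tempers them, the hydroxyalkylation is reversible, and the branched C10, the N-allyl group, slow addition and high dilution disfavour dipyrrylmethane formation.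

Step 9
Reactants: 17 tricyclic alkenylpyrrole lactone; 18 allyltrimethylsilane
Product: 19 C9-allyl tricyclic lactone (9R 10R 11R 12S 13S 20S)
Conditions: 18 (5 equiv), Tf2NH (1.2 equiv), CH2Cl2, −78 to −30 °C
Reagents that add atoms: none
Why: Protonation of the 2-alkenylpyrrole at C10 gives the azafulvenium ion, which the allylsilane captures at C9 (Hosomi–Sakurai-type allylation); protonation is reversible and only the C10 epimer with ethyl on the concave face leaves the convex face open, so H-10 and the allyl group both end on the convex face.

Step 10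
Reactants: 19 C9-allyl tricyclic lactone
Product: 20 tetracyclic dihydroazepine (C6=C7)
Conditions: second-generation Grubbs catalyst (5 mol %), CH2Cl2, 0.005 M, 40 °C
Reagents that add atoms: none
Why: Ring-closing metathesis of the N-allyl and C9-allyl groups, the only two alkenes left, should close the seven-membered ring without touching any stereocentre.

Step 11
Reactants: 20 tetracyclic dihydroazepine
Product: 21 tetracyclic keto ester
Conditions: H2 (1 atm), Pd/C, EtOAc, rt
Reagents that add atoms: none
Why: Catalytic hydrogenation saturates the isolated cis-alkene, while the tetrasubstituted acylpyrrole and its vinylogous-amide ketone are inert under these conditions.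

Step 12
Reactants: 21 tetracyclic keto ester
Product: 23 target CNP0232452.1, via hydroxy ester 22 (not isolated)
Conditions: (S)-Me-CBS oxazaborolidine (20 mol %), BH3·SMe2 (1.0 equiv), THF, −20 °C; H2O; then DBU (20 mol %), CH2Cl2, rt
Reagents that add atoms: none
Why: The Corey–Bakshi–Shibata reduction treats the pyrrolyl group as the large and the CH2 group as the small substituent and should give the 18R alcohol, and base-catalysed lactonisation onto the methyl ester then closes the trans lactone without acid that could ionise C18.

Compound list
1 | propanal | CCC=O | starting material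
2 | nitromethane | C[N+](=O)[O-] | starting material
3 | 1-nitrobutan-2-ol (racemic) | CCC(O)C[N+](=O)[O-] | intermediate
4 | 1-nitrobutan-2-yl methanesulfonate (racemic, not isolated) | CCC(C[N+](=O)[O-])OS(C)(=O)=O | intermediate
5 | (E)-1-nitrobut-1-ene | CC/C=C/[N+](=O)[O-] | intermediate
6 | 3-methylfuran-2(5H)-one | CC1=CCOC1=O | starting material
7 | (5S)-3-methyl-5-(1-nitrobutan-2-yl)furan-2(5H)-one, epimers at C10 | CCC(C[N+](=O)[O-])[C@H]1OC(=O)C(C)=C1 | intermediate
8 | 2-[(2S)-4-methyl-5-oxo-2,5-dihydrofuran-2-yl]butanal, epimers at C10 | CCC(C=O)[C@H]1OC(=O)C(C)=C1 | intermediate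
9 | pyrrole | c1cc[nH]c1 | starting material
10 | allyl bromide | C=CCBr | starting material
11 | 1-allylpyrrole | C=CCn1cccc1 | intermediate
12 | (S)-4-methoxy-3-methyl-4-oxobutanoic acid | OC(=O)C[C@H](C)C(=O)OC | starting material
13 | methyl (S)-4-chloro-2-methyl-4-oxobutanoate | ClC(=O)C[C@H](C)C(=O)OC | intermediate
14 | methyl (2S)-4-(1-allylpyrrol-2-yl)-2-methyl-4-oxobutanoate | C=CCn1cccc1C(=O)C[C@H](C)C(=O)OC | intermediate
15 | 5-(1-hydroxyalkyl)-2-acylpyrrole carrying the intact (11S)-butenolide, epimers at C9 and C10 (not isolated) | CCC(C(O)c1ccc(C(=O)C[C@H](C)C(=O)OC)n1CC=C)[C@H]1OC(=O)C(C)=C1 | intermediate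
16 | 5-alkenyl-2-acylpyrrole, C9=C10 with C9a cis to C11, intact (11S)-butenolide (not isolated) | CC/C(=C/c1ccc(C(=O)C[C@H](C)C(=O)OC)n1CC=C)[C@H]1OC(=O)C(C)=C1 | intermediate
17 | N-allyl-3-acylpyrrole fused at C9a–C1 to ring C (C9=C10, ethyl on C10), ring C cis-fused at C11–C12 to the α-methyl-γ-lactone; H-11, H-12, H-13 all cis; 11S,12S,13S,20S | CCC1=Cc2c(cc(C(=O)C[C@H](C)C(=O)OC)n2CC=C)[C@@H]2[C@H](C)C(=O)O[C@H]12 | intermediate
18 | allyltrimethylsilane | C=CC[Si](C)(C)C | starting material
19 | saturated ring C with allyl on C9 trans to ethyl on C10; 9R,10R,11R,12S,13S,20S | CC[C@H]1[C@H]2OC(=O)[C@@H](C)[C@H]2c2cc(C(=O)C[C@H](C)C(=O)OC)n(CC=C)c2[C@@H]1CC=C | intermediate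
20 | tetracycle with a 2,5-dihydroazepine ring (cis C6=C7) | CC[C@H]1[C@H]2OC(=O)[C@@H](C)[C@H]2c2cc(C(=O)C[C@H](C)C(=O)OC)n3c2[C@@H]1C/C=C\C3 | intermediate
21 | tetracyclic C18 ketone with the (20S)-methyl ester side chain | CC[C@H]1[C@H]2OC(=O)[C@@H](C)[C@H]2c2cc(C(=O)C[C@H](C)C(=O)OC)n3c2[C@@H]1CCCC3 | intermediate
22 | (18R)-hydroxy ester (not isolated) | CC[C@H]1[C@H]2OC(=O)[C@@H](C)[C@H]2c2cc([C@H](O)C[C@H](C)C(=O)OC)n3c2[C@@H]1CCCC3 | intermediate
23 | CNP0232452.1; 9R,10R,11R,12S,13S,18R,20S | CC[C@H]1[C@H]2OC(=O)[C@@H](C)[C@H]2c2cc([C@H]3C[C@H](C)C(=O)O3)n3c2[C@@H]1CCCC3 | target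

Total step count: 12.
Longest linear sequence: 9 (steps 1, 2, 3, 4, 8, 9, 10, 11, 12).

Steps most likely to fail

Step 8.
- What may go wrong: the deactivated pyrrole may attack the hindered aldehyde too slowly. Acid-induced β-elimination of the allylic carboxylate from 8 (loss of C11), first attack through C1, or capture of the azafulvenium ion by a second pyrrole could then take over.
- Fallback: it sets out from 8 and 14, returns at 17, and separates the two bond formations around a preformed, stronger electrophile. Aldehyde 8 is converted with HC(OMe)3 and PPTS in MeOH into the dimethyl acetal F1. TMSOTf and 2,6-di-tert-butylpyridine at −78 °C generate the oxocarbenium ion from F1, which 14 captures at C9a to give the α-methoxyalkylpyrrole F2. EtAlCl2 in CH2Cl2 at 0 °C then closes ring C by the Michael addition and expels methanol to give 17.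

Step 9.
- What may go wrong: protodesilylation of the allylsilane by the strong acid, acid-induced oligomerisation of the alkenylpyrrole, or poor facial selectivity at C9 and C10.
- Fallback: it sets out from 17, returns at 19, and stores the cation as an isolable compound. p-Toluenesulfinic acid in CH2Cl2 adds across C9=C10 (proton to C10, sulfinate to C9) to give the C9 sulfone F3, which can be purified. EtAlCl2 with allyltrimethylsilane at −78 °C ionises F3 under aprotic conditions, and the allyl group enters from the convex face to give 19.

Step 4.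
- What may go wrong: the reduction may stall at the oxime or run on to the amine, and long exposure of the β-acyloxy aldehyde to the medium may cause β-elimination.
- Fallback: it sets out from 7, returns at 8, and splits the redox and hydrolysis events. SnCl2·2H2O, PhSH and Et3N reduce the nitro group of 7 to the aldoxime F4. Oxime exchange with aqueous glyoxylic acid at rt then releases 8 under mild conditions.

Further compounds
F1 | step 8 | (5S)-5-(1,1-dimethoxybutan-2-yl)-3-methylfuran-2(5H)-one, epimers at C10 | CCC(C(OC)OC)[C@H]1OC(=O)C(C)=C1
F2 | step 8 | 5-(1-methoxyalkyl)-2-acylpyrrole carrying the intact (11S)-butenolide, epimers at C9 and C10 | CCC(C(OC)c1ccc(C(=O)C[C@H](C)C(=O)OC)n1CC=C)[C@H]1OC(=O)C(C)=C1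
F3 | step 9 | C9 p-tolyl sulfone of the saturated tricycle, epimers at C9 | CC[C@H]1[C@H]2OC(=O)[C@@H](C)[C@H]2c2cc(C(=O)C[C@H](C)C(=O)OC)n(CC=C)c2C1S(=O)(=O)c1ccc(C)cc1
F4 | step 4 | 2-[(2S)-4-methyl-5-oxo-2,5-dihydrofuran-2-yl]butanal oxime, epimers at C10 | CCC(C=NO)[C@H]1OC(=O)C(C)=C1
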